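The violet flask leaves a leftover: its other capture product averages 44.5% and its target 39.7%, so 15.9% of the starting material is missing from the readings.

| setting | violet | amber | flask |
|---|---|---|---|
| starting material | 0.80 M | 0.80 M | 0.80 M |
| first nucleophile | 0.64 M | 0.64 M | 0.640 M |
| second nucleophile | 1.2 M | 1.8 M | 1.20 M |
| remark | the very flask that is asked about, followed so far | run made earlier |  |
| time |  |  | 25 h |

| run | time / h | other capture product / % | target / % |
|---|---|---|---|
| violet | 1.50 | 43.7 | 38.7 |
| violet | 3.00 | 45.2 | 39.4 |
| violet | 5.00 | 44.5 | 38.6 |
| violet | 6.00 | 44.2 | 40.9 |
| violet | 8.00 | 44.7 | 40.8 |
| amber | 4.00 | 54.2 | 34.9 |
| amber | 8.00 | 54.7 | 35.6 |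
| amber | 10.0 | 56.3 | 34.7 |
| amber | 15.0 | 53.0 | 34.8 |
| amber | 20.0 | 56.2 | 33.0 |

(scatter of a reading: 1 percentage point)

- a species is counted by the starting material in it: one side product counts as two
- steps under discussion: starting material <-> intermediate; second nucleophile + intermediate -> other capture product; first nucleophile + intermediate -> target; starting material + target -> side product

* share of other capture product in other capture product plus target at 20 s
* share of other capture product in other capture product plus target at 25 h

I book this gap as side product. Each side product counts as two, one of which was a target, so 7.93% of target was formed and then eaten. This correction is what I need, since it raises the first nucleophile spent from 49.6% to 59.5% of its charge.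

Each capture runs at its rate constant times its nucleophile times the intermediate. The intermediate therefore cancels between the two captures, and the natural logarithm of the fraction left of second nucleophile is a fixed multiple of the same logarithm for first nucleophile. The violet flask gives 0.389 for that multiple. The amber flask, with a different charge, gives 0.405. Their mean, 0.397, is the capture ratio, the second nucleophile's capture constant over the first nucleophile's, or selectivity factor.

It costs no rate of the first step. Taking the charges as still nearly whole at 20 s, I multiply the ratio by each charge and get an early share of 42.7%. The readings stand still within their scatter, in the amber flask up to 20.0 h, so for 25 h I take the violet plateau, 52.8%.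

The forecast says 43.2% and 52.8%. For the early time it reasons that “the share is the initial one”, and its figure stands a little above mine.

The flask gives 43.0% and 53.4%.

    starting material ⇌ intermediate (K = 0.00260, k = 0.150 min⁻¹)
    second nucleophile + intermediate → other capture product (k = 10.0 M⁻¹ min⁻¹)
    first nucleophile + intermediate → target (k = 25.0 M⁻¹ min⁻¹)
    starting material + target → side product (k = 0.0180 M⁻¹ min⁻¹)

In the violet flask, while starting material remains, both captures run and target is also lost to side product, though at 0.235 h target is made 6.25 times faster than it is used up. By 2.50 h starting material stands at 0.302%, with target 39.2%, other capture product 44.8% and side product 15.7%; at 25.0 h other capture product stands at 45.0%, and the share is the same at 250 h.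

On a neighbour charged with 3.0 M of second nucleophile, the ratio 0.397 gives an early share of 65.1%. The computed value there is 65.3%.

The data are simulated with made-up constants, noise included.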